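Everything rests on disconnecting the C4–C4a bond, the bond between the carbonyl carbon and ring A. An acid-mediated Friedel–Crafts cycliacylation of an ethyl 3-aryloxyacrylate closes the pyranone ring (ring C) in one operation at the chromone oxidation level. It exploits that C4a is the only hydrogen-bearing ring A carbon ortho to O1 and lies ortho and para to the methoxy oxygens on C5 and C7. The precursor is an open aryl vinyl ether from a phenol and ethyl propiolate; the acrylate also masks that phenol while a formyl group is turned into the C5 methoxy group. The C2 stereocenter (S) is set last by catalyst-controlled 1,4-addition of the ring B boronic acid.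

Key step: step 4

Remark on the chemistry: atoms are numbered as in a flavanone (O1, C2, C3, C4, C4a, C5 to C8, C8a). Ring A is the trimethoxybenzo ring, ring B the 3,4-dimethoxyphenyl group and ring C the pyranone. The configuration at C2 in the given structure is S.

**Route**

Step 1
Reactants: 1 3-hydroxy-4,5-dimethoxybenzaldehyde; 2 ethyl propiolate
Product: 3 ethyl (E)-3-(5-formyl-2,3-dimethoxyphenoxy)acrylate
Conditions: DABCO (10 mol%), CH2Cl2, 0 °C to rt
Reagents that add atoms: none
Why: Amine-catalysed oxa-Michael (phenol–yne) addition, in which the phenoxide of 1 adds to the β-carbon of the propiolate and the thermodynamically preferred (E)-3-aryloxyacrylate should result, the meta aldehyde being a spectator and the alkene geometry being equilibrated later in any case.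

Step 2
Reactants: 3 ethyl (E)-3-(5-formyl-2,3-dimethoxyphenoxy)acrylate
Product: 5 ethyl (E)-3-(5-hydroxy-2,3-dimethoxyphenoxy)acrylate, via aryl formate 4 (not isolated)
Conditions: mCPBA, CH2Cl2, 0 °C to rt; then MeOH, KHCO3 (cat.), rt
Reagents that add atoms: mCPBA (3-chloroperoxybenzoic acid), O=C(OO)c1cccc(Cl)c1
Why: Baeyer–Villiger (Dakin-type) oxidation, in which the aryl group activated by its para methoxy group should migrate in preference to hydride to give the aryl formate, whose near-neutral methanolysis frees the phenol without touching the electron-poor aryloxyacrylate.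

Step 3
Reactants: 5 ethyl (E)-3-(5-hydroxy-2,3-dimethoxyphenoxy)acrylate
Product: 6 ethyl (E)-3-(2,3,5-trimethoxyphenoxy)acrylate
Conditions: MeI, K2CO3, acetone, 40 °C
Reagents that add atoms: iodomethane (MeI), CI
Why: Williamson O-methylation (SN2) of the phenoxide, which with excess MeI should be faster than any phenoxide exchange at the β-carbon of the aryloxyacrylate.

Step 4
Reactants: 6 ethyl (E)-3-(2,3,5-trimethoxyphenoxy)acrylate
Product: 8 5,7,8-trimethoxy-4H-chromen-4-one, via (Z)-ester 7 (not isolated)
Conditions: Eaton's reagent (P2O5 in MeSO3H, 1:10 w/w), 0.1 M, 50 °C; then ice, aq. NaHCO3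
Reagents that add atoms: none
Why: In the strong, dehydrating acid the push–pull ester is O-protonated to a delocalised cation (aryl–O+=CH–CH=C(OH)OEt) whose former C=C bond has single-bond character, so (E)-6 should equilibrate with (Z)-7, the only geometry in which the acyl carbon can reach ring A. The activated acyl carbon (protonated ester or, after loss of ethanol, the acylium ion) is then attacked by C4a in an intramolecular Friedel–Crafts acylation, and loss of ethanol and of the ring proton gives the benzo-fused 4-pyranone. The closest known reactions are the acid-mediated cyclisation of 3-aryloxyacrylic acids and aryloxyfumarates to chromones, the Simonis chromone synthesis (ring closure of β-aryloxycrotonate esters under P2O5) and the Gould–Jacobs cycliacylation of β-anilinoacrylate esters in Eaton's reagent. Ring C closes in the 6-exo-trig mode (6-exo-dig if the free acylium ion is the electrophile) by forming the C4–C4a bond, and no stereocenter is created. The step needs site selectivity for C4a over C6 and ring closure over intermolecular acylation: C4a is the only hydrogen-bearing carbon ortho to O1 (C8 carries OMe), it is ortho to O1 and the C5 methoxy oxygen and para to the C7 methoxy oxygen, and C6 cannot be reached through a six-membered transition state. The chromone formed is a deactivated vinylogous ester and should not react further.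

Step 5
Reactants: 8 5,7,8-trimethoxy-4H-chromen-4-one; 9 (3,4-dimethoxyphenyl)boronic acid
Product: 10 (2S)-2-(3,4-dimethoxyphenyl)-5,7,8-trimethoxy-2,3-dihydro-4H-chromen-4-one (the target)
Conditions: [Rh(OH)((S)-BINAP)]2 (3 mol%), 9 (3 equiv), 1,4-dioxane/H2O (10:1), 40 °C
Reagents that add atoms: none
Why: Hayashi–Miyaura rhodium-catalysed asymmetric 1,4-addition, in which the aryl rhodium species carrying (S)-BINAP should insert the C2=C3 bond of the chromone on the face predicted by the established model for cyclic enones ((S)-BINAP gives (S)-3-arylcycloalkanones, which corresponds in space to a (2S)-flavanone), so that C2 is set as S under catalyst control, and protonation of the oxa-π-allyl rhodium enolate by water releases the ketone without added base.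

**Compound list**

1 | 3-hydroxy-4,5-dimethoxybenzaldehyde | O=Cc1cc(O)c(OC)c(OC)c1 | starting material
2 | ethyl propiolate (ethyl prop-2-ynoate) | C#CC(=O)OCC | starting material
3 | ethyl (E)-3-(5-formyl-2,3-dimethoxyphenoxy)acrylate | CCOC(=O)/C=C/Oc1cc(C=O)cc(OC)c1OC | intermediate
4 | ethyl (E)-3-[5-(formyloxy)-2,3-dimethoxyphenoxy]acrylate | CCOC(=O)/C=C/Oc1cc(OC=O)cc(OC)c1OC | intermediate
5 | ethyl (E)-3-(5-hydroxy-2,3-dimethoxyphenoxy)acrylate | CCOC(=O)/C=C/Oc1cc(O)cc(OC)c1OC | intermediate
6 | ethyl (E)-3-(2,3,5-trimethoxyphenoxy)acrylate | CCOC(=O)/C=C/Oc1cc(OC)cc(OC)c1OC | intermediate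
7 | ethyl (Z)-3-(2,3,5-trimethoxyphenoxy)acrylate | CCOC(=O)/C=C\Oc1cc(OC)cc(OC)c1OC | intermediate
8 | 5,7,8-trimethoxy-4H-chromen-4-one | O=C1C=COc2c(OC)c(OC)cc(OC)c12 | intermediate
9 | (3,4-dimethoxyphenyl)boronic acid | COc1ccc(B(O)O)cc1OC | starting material
10 | (2S)-2-(3,4-dimethoxyphenyl)-5,7,8-trimethoxy-2,3-dihydro-4H-chromen-4-one | COc1ccc([C@@H]2CC(=O)c3c(OC)cc(OC)c(OC)c3O2)cc1OC | target

**Summary**

Total step count: 5. Longest linear sequence: 5 steps (1 to 3 to 5 to 6 to 8 to 10).

**Steps most likely to fail**

Risk 1 (step 4, the key step): the E to Z equilibration may be too slow at the ester level, so that C-protonation of the enol ether and cleavage of the aryl vinyl ether, or intermolecular acylation at C6, compete with ring closure. The fallback sets out from 6 and comes back at 8, and removes the geometric constraint by saturating the tether. Hydrogenation of 6 (H2, Pd/C, EtOAc) should give ethyl 3-(2,3,5-trimethoxyphenoxy)propanoate F1. Saponification of this ester (LiOH, THF/H2O, then aqueous acid) should give 3-(2,3,5-trimethoxyphenoxy)propanoic acid F2. The classical cyclisation of 3-aryloxypropanoic acids through the mixed anhydride (TFAA, CH2Cl2, 0 °C to rt) closes the same C4–C4a bond and should give 5,7,8-trimethoxychroman-4-one F3. Dehydrogenation of this chromanone with IBX (DMSO, 80 °C) returns to 8.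

Risk 2 (step 5): the 1,4-addition to this electron-rich vinylogous ester may be slow relative to protodeboronation of 9. Facial selectivity may be insufficient. Reversible ring opening of the rhodium enolate or of the product (retro-oxa-Michael) may erode the configuration at C2. The fallback sets out from 8 and comes back at 10, and gives up enantioselective bond formation in favour of resolution. Addition of 9 to 8 with an achiral cationic divalent palladium catalyst (Pd(OCOCF3)2, 2,2'-bipyridine, NH4PF6, ClCH2CH2Cl/H2O, 60 °C) has no configuration to protect, so the conditions can be forced. It should give racemic 2-(3,4-dimethoxyphenyl)-5,7,8-trimethoxychroman-4-one F4. Preparative chromatography of this racemate on a chiral stationary phase (amylose tris(3,5-dimethylphenylcarbamate)) then delivers the (2S)-enantiomer 10.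

Risk 3 (step 2): hydride migration may compete with aryl migration and give the benzoic acid, and the aryloxyacrylate may be lost or exchanged while the formate is cleaved and the phenol is exposed. The fallback sets out from 1 and comes back at 6, and carries out the formyl-to-methoxy exchange before the acrylate is introduced. Benzylation of 1 (BnBr, K2CO3, DMF) should give 3-(benzyloxy)-4,5-dimethoxybenzaldehyde F5. Baeyer–Villiger oxidation of this aldehyde (mCPBA, CH2Cl2) should give 3-(benzyloxy)-4,5-dimethoxyphenyl formate F6. Methanolysis (K2CO3, MeOH) should cleave the formate to 3-(benzyloxy)-4,5-dimethoxyphenol F7. Methylation of this phenol (MeI, K2CO3, acetone) should give 1-(benzyloxy)-2,3,5-trimethoxybenzene F8. Hydrogenolysis of the benzyl ether (H2, Pd/C, EtOAc) should give 2,3,5-trimethoxyphenol F9. DABCO-catalysed addition of this phenol to 2 (CH2Cl2, rt) returns to 6.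

Further compounds
F1 | step 4 | ethyl 3-(2,3,5-trimethoxyphenoxy)propanoate | CCOC(=O)CCOc1cc(OC)cc(OC)c1OC
F2 | step 4 | 3-(2,3,5-trimethoxyphenoxy)propanoic acid | OC(=O)CCOc1cc(OC)cc(OC)c1OC
F3 | step 4 | 5,7,8-trimethoxychroman-4-one | O=C1CCOc2c(OC)c(OC)cc(OC)c12
F4 | step 5 | racemic 2-(3,4-dimethoxyphenyl)-5,7,8-trimethoxychroman-4-one | COc1ccc(C2CC(=O)c3c(OC)cc(OC)c(OC)c3O2)cc1OC
F5 | step 2 | 3-(benzyloxy)-4,5-dimethoxybenzaldehyde | O=Cc1cc(OCc2ccccc2)c(OC)c(OC)c1
F6 | step 2 | 3-(benzyloxy)-4,5-dimethoxyphenyl formate | O=COc1cc(OCc2ccccc2)c(OC)c(OC)c1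
F7 | step 2 | 3-(benzyloxy)-4,5-dimethoxyphenol | Oc1cc(OCc2ccccc2)c(OC)c(OC)c1
F8 | step 2 | 1-(benzyloxy)-2,3,5-trimethoxybenzene | COc1cc(OCc2ccccc2)c(OC)c(OC)c1
F9 | step 2 | 2,3,5-trimethoxyphenol | COc1cc(O)c(OC)c(OC)c1
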